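The readings were generated by integration from invented constants, noise included.

Watch the partner, not the clock.

common to all: left-handed substrate 0.10 M; right-handed substrate 0.10 M; racemization catalyst 15 mM

|  | partner | impurity | remark | time |
|---|---|---|---|---|
| east | 0.40 M | 0.95 mM | run made earlier |  |
| south-east | 0.40 M | 3.8 mM | run made earlier |  |
| flask | 0.400 M | 1.9 mM |  | 30 h |

| run | time / h | left-handed product / % | right-handed product / % | left-handed substrate / % |
|---|---|---|---|---|
| east | 1.50 | 29.1 | 2.0 | 34.8 |
| east | 5.00 | 43.0 | 3.8 | 27.5 |
| east | 8.00 | 43.6 | 2.7 | 28.2 |
| east | 12.0 | 42.8 | 1.5 | 28.4 |
| east | 20.0 | 44.0 | 2.5 | 28.7 |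
| south-east | 1.33 | 27.6 | 0.9 | 34.0 |
| south-east | 2.50 | 35.9 | 0.4 | 30.7 |
| south-east | 5.00 | 41.6 | 1.5 | 26.7 |
| south-east | 10.0 | 43.7 | 3.1 | 28.3 |
| south-east | 20.0 | 41.9 | 3.4 | 26.7 |

(each reading ± 1 percentage point)

- partner is single-handed; left-handed substrate and right-handed substrate are mirror images of each other, charged as a racemate, each of them at the stated concentration
- steps thought possible: racemization catalyst + impurity -> spent catalyst; partner + right-handed substrate -> right-handed product; partner -> decomposed reagent; racemization catalyst <-> dormant form; partner + left-handed substrate -> left-handed product; left-handed substrate + racemization catalyst <-> right-handed substrate + racemization catalyst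
- an excess is below zero if the other one leads
- the handed part of partner does not stay in what it makes, so the products of the two hands are mirror images too

- left-handed product and right-handed product together, in percent of the left-handed substrate and right-handed substrate charged together, at 30 h
- excess of left-handed product over right-handed product in the product at 30 h
- whether the exchange between left-handed substrate and right-handed substrate keeps pace with the reaction: how far the product's excess at 30 h gets from its value without exchange to its value with instant exchange (above 80 % keeps pace, below 20 % hardly takes part, else lags behind)

Why do the earlier runs stall? Product levels off near 45.8 % of the charge in both, with about half of the substrate unreacted.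

Could the racemization catalyst be to blame? In the listed steps it swaps hands and makes no product. So I suppose the stall marks the end of the partner.

What do you carry forward? Let s be left-handed plus right-handed substrate at any moment, T their charge, B the partner charge and x the product made. If the hands stay equal, partner goes to product and to decomposed reagent in the ratio s/C. The crossing concentration, C, is the s at which those two losses are equal. Integrating until the partner has run out gives B = x + C ln(T/(T−x)). My reading from the plateau is C = 0.503 M.

The weak spot: do the hands stay equal? In the east run at 1.50 h, left-handed substrate reads 34.8 % and right-handed, by difference, 34.1 %, within the scatter of 1 percentage point per reading.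

And the flask? Its charge of 0.200 M is smaller than C, so decomposition leads from the start, when product's share of the partner being used is 28.5 %; that share is for the start and falls as substrate is used. Its partner charge matches the runs, so my reckoning gives the plateau again.

The forecast, from the same readings, gave y 45.8 % (43.5 % to 48 %), eP 88 % (84.5 % to 91 %) and keeps pace: “The partner has evidently decomposed, and the flask has the same partner charge, so 30 h should sit on the same plateau.”

    racemization catalyst + impurity → spent catalyst (k = 3500 M⁻¹ min⁻¹)
    partner + right-handed substrate → right-handed product (k = 0.00180 M⁻¹ min⁻¹)
    partner → decomposed reagent (k = 0.00900 min⁻¹)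
    racemization catalyst ⇌ dormant form (K = 0.230, k = 0.0210 min⁻¹)
    partner + left-handed substrate → left-handed product (k = 0.0330 M⁻¹ min⁻¹)
    left-handed substrate + racemization catalyst ⇌ right-handed substrate + racemization catalyst, rate k6*[racemization catalyst]*[left-handed substrate] forward; the back reaction follows from the equilibrium constant (k = 22.0 M⁻¹ min⁻¹)

The flask gives y 44.9 %, eP 89.5 % and keeps pace, 98 % of the way. With decomposition struck out, y is 99.9 %. By C, product's share of the partner falls from 28.5 % at the start to 18.0 % at the flask's final substrate level; partner stands at 0 % by 15.0 h.

With 1.0 M of partner and the rest as in the flask, repeated substitution into the rule gives y 80.9 %. The computed neighbour gives 79.9 %, with eP 89.3 %.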